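**Strategy.** Everything rests on cutting the C3–C4 single bond of the cross-conjugated diene (germacrane numbering): C3 is the enol-ether carbon of the 3(2H)-furanone ring (O, C3, C2, C1, C10) and C4 carries the exocyclic methylene C15. The furanone alkene C2=C3 is an enone with a free C3–H, so a macrocyclising intramolecular Heck reaction of a 2-bromoallylic alcohol (C4–Br, C5–OH) makes this bond, the diene and the ten-membered carbocycle C1–C10 (furanone as bridge) in one operation. Its precursor is an open-chain furanone–lactone built by a Barbier union of two chiral fragments, with the α-methylene lactone masked as its dimethylamine adduct.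

Key step: step 16

Remark: atoms are numbered as in the germacrane skeleton (C1 ketone, C2=C3 furanone alkene, C4=C15, C5 carbinol, C6 lactone O–CH, C7, C8 ester carbinol, C9, C10 quaternary, C11=C13, C12 lactone C=O). C11 of the amine adducts 27–30 is expected as an epimer mixture, is erased in step 17, and is left undefined in their SMILES.

**Fragment 1 (C8–C10, C1–C3)**

Step 1
Reactants: 1 (S)-lactic acid; 2 pivalaldehyde
Product: 3 (2S,5S)-2-tert-butyl-5-methyl-1,3-dioxolan-4-one
Conditions: TsOH·H2O (cat.), H2SO4 (cat.), pentane, reflux (Dean–Stark); crystallisation at −78 °C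
Reagents that add atoms: pivalaldehyde (2), CC(C)(C)C=O
Why: Acid-catalysed acetalisation gives the thermodynamically and crystallisation-favoured cis dioxolanone, so the lactate centre fixes the new acetal centre (self-regeneration-of-stereocentres template).

Step 2
Reactants: 3 (2S,5S)-2-tert-butyl-5-methyl-1,3-dioxolan-4-one; 4 allyl bromide
Product: 5 (2S,5R)-5-allyl-2-tert-butyl-5-methyl-1,3-dioxolan-4-one
Conditions: LiN(i-Pr)2, THF, −78 °C; allyl bromide, −78 → −30 °C
Reagents that add atoms: allyl bromide (4), C=CCBr
Why: Enolate alkylation of the dioxolanone occurs on the face opposite the tert-butyl group, so the acetal centre relays the lactate configuration into the quaternary carbon that becomes C10 (R).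

Step 3
Reactants: 5 (2S,5R)-5-allyl-2-tert-butyl-5-methyl-1,3-dioxolan-4-one; 6 N,O-dimethylhydroxylamine hydrochloride
Product: 7 (2R)-2-hydroxy-N-methoxy-N,2-dimethylpent-4-enamide
Conditions: i-PrMgCl (preformed ClMgN(OMe)Me), THF, −20 → 0 °C
Reagents that add atoms: N,O-dimethylhydroxylamine hydrochloride (6), CNOC.Cl
Why: Aminolysis of the activated dioxolanone carbonyl by the magnesium amide (Weinreb amide formation) opens the acetal and expels pivalaldehyde without touching the quaternary centre.

Step 4
Reactants: 7 (2R)-2-hydroxy-N-methoxy-N,2-dimethylpent-4-enamide; 8 ethynylmagnesium bromide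
Product: 11 (2R)-2-methyl-2-(prop-2-en-1-yl)furan-3(2H)-one, via hydroxy ynone 9 (not isolated), via diethylamino enaminone 10 (not isolated)
Conditions: HC≡CMgBr (3 equiv), THF, 0 °C; aq NH4Cl; then Et2NH, EtOH, rt; then 1 M HCl, THF, rt
Reagents that add atoms: ethynylmagnesium bromide (8), C#C[Mg]Br
Why: The Weinreb ketone synthesis stops at the ynone, conjugate addition of Et2NH gives the (E)-enaminone, and acid then drives 5-exo attack of the tertiary hydroxyl on the protonated enaminone with loss of the amine (hydroxy-ynone to 3(2H)-furanone cyclisation), leaving C3–H free.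

Step 5
Reactants: 11 (2R)-2-methyl-2-(prop-2-en-1-yl)furan-3(2H)-one
Product: 12 2-[(2R)-2-methyl-3-oxo-2,3-dihydrofuran-2-yl]acetaldehyde
Conditions: OsO4 (2 mol%), NaIO4, 2,6-lutidine, dioxane/H2O, rt
Reagents that add atoms: osmium tetroxide, O=[Os](=O)(=O)=O; sodium periodate, [Na+].[O-][I](=O)(=O)=O
Why: Lemieux–Johnson oxidation should cleave the monosubstituted allyl alkene much faster than the carbonyl-deactivated push–pull furanone alkene, and the buffered medium keeps the β-oxy aldehyde from eliminating.

**Fragment 2 (C4–C7, C11–C13, C15)**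

Step 6
Reactants: 13 acrolein
Product: 15 2-bromoacrolein, via 2,3-dibromopropanal 14 (not isolated)
Conditions: Br2, CH2Cl2, −78 → 0 °C; then Et3N, 0 °C
Reagents that add atoms: bromine, BrBr
Why: Bromine addition to the alkene followed by amine-induced E2 loss of HBr from the acidic α-position is the standard preparation of 2-bromoacrolein.

Step 7
Reactants: 15 2-bromoacrolein; 16 vinylmagnesium bromide
Product: 17 rac-2-bromopenta-1,4-dien-3-ol
Conditions: THF, −78 °C; aq NH4Cl
Reagents that add atoms: vinylmagnesium bromide (16), C=C[Mg]Br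
Why: 1,2-Grignard addition to the unhindered aldehyde at low temperature should outpace conjugate addition and bromine–magnesium exchange, giving the racemic bis-allylic alcohol.

Step 8
Reactants: 17 rac-2-bromopenta-1,4-dien-3-ol
Product: 18 (1S)-2-bromo-1-[(2S)-oxiran-2-yl]prop-2-en-1-ol
Conditions: Ti(OiPr)4, D-(−)-diisopropyl tartrate, t-BuOOH (0.55 equiv), 4 Å molecular sieves, CH2Cl2, −20 °C
Reagents that add atoms: tert-butyl hydroperoxide, CC(C)(C)OO
Why: Sharpless asymmetric epoxidation in kinetic-resolution mode should epoxidise the S alcohol fast, only at its unhalogenated vinyl group and with the usual erythro selectivity, which sets C5 (by selection) and C6 (by reagent-controlled face delivery) as the anti pair and leaves the R alcohol behind.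

Step 9
Reactants: 18 (1S)-2-bromo-1-[(2S)-oxiran-2-yl]prop-2-en-1-ol
Product: 19 tert-butyl{[(1S)-2-bromo-1-[(2S)-oxiran-2-yl]prop-2-en-1-yl]oxy}dimethylsilane
Conditions: TBSCl, imidazole, DMF, 0 °C → rt
Reagents that add atoms: tert-butyldimethylsilyl chloride, CC(C)(C)[Si](C)(C)Cl
Why: Silylation under neutral imidazole conditions protects the C5 hydroxyl while avoiding base-induced Payne rearrangement of the epoxy alcohol.

Step 10
Reactants: 19 tert-butyl{[(1S)-2-bromo-1-[(2S)-oxiran-2-yl]prop-2-en-1-yl]oxy}dimethylsilane
Product: 20 (3S,4S)-2-bromo-3-[(tert-butyldimethylsilyl)oxy]hexa-1,5-dien-4-ol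
Conditions: Me3S+ I−, n-BuLi, THF, −10 °C → rt
Reagents that add atoms: trimethylsulfonium iodide, C[S+](C)C.[I-]
Why: Dimethylsulfonium methylide opens the terminal epoxide at its CH2 carbon and the betaine eliminates Me2S through a second ylide (one-carbon homologation of an epoxide to an allylic alcohol), so the C6–O bond and its configuration are untouched.

Step 11
Reactants: 20 (3S,4S)-2-bromo-3-[(tert-butyldimethylsilyl)oxy]hexa-1,5-dien-4-ol; 21 2-(bromomethyl)acrylic acid
Product: 22 (3S,4S)-2-bromo-3-[(tert-butyldimethylsilyl)oxy]hexa-1,5-dien-4-yl 2-(bromomethyl)prop-2-enoate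
Conditions: DCC, DMAP (cat.), CH2Cl2, 0 °C
Reagents that add atoms: 2-(bromomethyl)acrylic acid (21), C=C(CBr)C(=O)O
Why: Steglich esterification at 0 °C should acylate the free allylic hydroxyl without displacing the allylic bromide.

Step 12
Reactants: 22 (3S,4S)-2-bromo-3-[(tert-butyldimethylsilyl)oxy]hexa-1,5-dien-4-yl 2-(bromomethyl)prop-2-enoate
Product: 23 (5S)-3-(bromomethyl)-5-[(1S)-2-bromo-1-[(tert-butyldimethylsilyl)oxy]prop-2-en-1-yl]furan-2(5H)-one
Conditions: second-generation Grubbs catalyst RuCl2(=CHPh)(PCy3)(H2IMes) (5 mol%), toluene (5 mM), 80 °C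
Reagents that add atoms: none
Why: Ring-closing metathesis of the acrylate with the monosubstituted allyl alkene gives the butenolide with loss of ethylene, the electron-poor 1,1-disubstituted bromoalkene being inert to the ruthenium carbene.

**Union and end game**

Step 13
Reactants: 12 2-[(2R)-2-methyl-3-oxo-2,3-dihydrofuran-2-yl]acetaldehyde; 23 (5S)-3-(bromomethyl)-5-[(1S)-2-bromo-1-[(tert-butyldimethylsilyl)oxy]prop-2-en-1-yl]furan-2(5H)-one
Product: 24 Barbier adduct with 8S alcohol (full name in the compound list)
Conditions: Zn dust, THF/sat. aq NH4Cl, 0 °C → rt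
Reagents that add atoms: none
Why: In this zinc Barbier (Dreiding–Schmidt) allylation the allylzinc attacks the aldehyde through its γ-carbon C7 on the ring face opposite the C6 side chain (C6/C7 trans), and because the butenolide locks the allyl unit in the E-type geometry a closed chair transition state should give the anti C7/C8 relation (C7 R, C8 S) while forming the α-methylene lactone.

Step 14
Reactants: 24 Barbier adduct with 8S alcohol; 25 3-methylbutanoic acid
Product: 26 8R isovalerate (full name in the compound list)
Conditions: PPh3, DIAD, toluene, 0 °C → rt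
Reagents that add atoms: 3-methylbutanoic acid (25), CC(C)CC(=O)O
Why: Mitsunobu esterification displaces the activated C8 carbinol by SN2 attack of the carboxylate with inversion, turning the 8S alcohol into the required 8R ester while the silyl ether keeps C5–O out of play.

Step 15
Reactants: 26 8R isovalerate
Product: 28 masked seco bromide with free C5 hydroxyl, via silylated amine adduct 27 (not isolated)
Conditions: Me2NH (2 M in THF), 0 °C; evaporate; HF·pyridine, THF/pyridine, 0 °C → rt; aq NaHCO3
Reagents that add atoms: dimethylamine, CNC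
Why: Aza-Michael addition of dimethylamine masks the α-methylene lactone, and the acidic HF·pyridine stage then removes the silyl ether and re-closes any furanone that the amine opened to its vinylogous amide, the same acid-driven cyclisation as in step 4.

Step 16
Reactants: 28 masked seco bromide with free C5 hydroxyl
Product: 29 masked macrocycle (dimethylamine adduct of the target)
Conditions: Pd(OAc)2 (20 mol%), PPh3 (40 mol%), Ag2CO3 (2 equiv), MeCN, 70 °C, syringe-pump addition to 1 mM
Reagents that add atoms: none
Why: Zerovalent palladium (from Pd(OAc)2/PPh3) inserts into the C4–Br bond, Ag2CO3 strips the bromide, and the cationic alkenylpalladium carbopalladates the furanone alkene with C4 going to C3 and palladium to C2 as an α-keto (enolate) species, which equilibrates through its O-bound form to the face syn to H3 and undergoes β-hydride elimination to restore C2=C3; carbonate removes HBr and returns zerovalent palladium. The closest known reaction type is the intramolecular Mizoroki–Heck reaction, specifically Heck-type β-C–H arylation or alkenylation of cyclic enones and chromones that ends in a formal anti β-hydride elimination. The closure is 9-exo-trig for the oxacycle C3–O–C10–C9–C8–C7–C6–C5–C4 (equally 10-endo-trig for the carbocycle C1–C10), and it turns the furanone into the one-atom oxygen bridge of the ten-membered ring. No stereocentre is created: C3 is sp3 only transiently and is flattened again, the diene geometry is dictated by the furanone ring, and C5, C6, C7, C8 and C10 are spectators. The step needs C3-over-C2 regioselectivity, secured by the enone/enol-ether polarisation of C2=C3 under cationic palladium; it needs chemoselectivity against the lactone methylene, secured by the amine mask (an unmasked C11=C13 would capture the alkenylpalladium in a fast 6-endo or 5-exo insertion); and it needs ring closure to beat dimerisation and reduction, secured by high dilution and hydride-free silver carbonate conditions.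

Step 17
Reactants: 29 masked macrocycle (dimethylamine adduct of the target)
Product: 31 target, via trimethylammonium iodide 30 (not isolated)
Conditions: MeI, MeCN, rt; evaporate; aq NaHCO3/CH2Cl2, rt
Reagents that add atoms: none
Why: Exhaustive N-methylation followed by mild-base E1cB (Hofmann-type) loss of trimethylamine from the β-ammonio lactone regenerates the C11=C13 methylene, erasing the C11 centre and releasing the target.

**Compound list**

1 | (S)-lactic acid | C[C@H](O)C(=O)O | starting material
2 | pivalaldehyde | CC(C)(C)C=O | starting material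
3 | (2S,5S)-2-tert-butyl-5-methyl-1,3-dioxolan-4-one (cis) | C[C@@H]1O[C@H](C(C)(C)C)OC1=O | intermediate
4 | allyl bromide | C=CCBr | starting material
5 | (2S,5R)-5-allyl-2-tert-butyl-5-methyl-1,3-dioxolan-4-one | C[C@]1(CC=C)O[C@H](C(C)(C)C)OC1=O | intermediate
6 | N,O-dimethylhydroxylamine hydrochloride | CNOC.Cl | starting material
7 | (2R)-2-hydroxy-N-methoxy-N,2-dimethylpent-4-enamide | C=CC[C@@](C)(O)C(=O)N(C)OC | intermediate
8 | ethynylmagnesium bromide | C#C[Mg]Br | starting material
9 | (4R)-4-hydroxy-4-methylhept-6-en-1-yn-3-one | C=CC[C@@](C)(O)C(=O)C#C | intermediate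
10 | (1E,4R)-1-(diethylamino)-4-hydroxy-4-methylhepta-1,6-dien-3-one | C=CC[C@@](C)(O)C(=O)/C=C/N(CC)CC | intermediate
11 | (2R)-2-methyl-2-(prop-2-en-1-yl)furan-3(2H)-one | C=CC[C@@]1(C)OC=CC1=O | intermediate
12 | 2-[(2R)-2-methyl-3-oxo-2,3-dihydrofuran-2-yl]acetaldehyde | O=CC[C@@]1(C)OC=CC1=O | intermediate
13 | acrolein | C=CC=O | starting material
14 | 2,3-dibromopropanal (racemic) | O=CC(Br)CBr | intermediate
15 | 2-bromoacrolein | C=C(Br)C=O | intermediate
16 | vinylmagnesium bromide | C=C[Mg]Br | starting material
17 | rac-2-bromopenta-1,4-dien-3-ol | C=CC(O)C(Br)=C | intermediate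
18 | (1S)-2-bromo-1-[(2S)-oxiran-2-yl]prop-2-en-1-ol | C=C(Br)[C@@H](O)[C@@H]1CO1 | intermediate
19 | tert-butyl{[(1S)-2-bromo-1-[(2S)-oxiran-2-yl]prop-2-en-1-yl]oxy}dimethylsilane | C=C(Br)[C@@H](O[Si](C)(C)C(C)(C)C)[C@@H]1CO1 | intermediate
20 | (3S,4S)-2-bromo-3-[(tert-butyldimethylsilyl)oxy]hexa-1,5-dien-4-ol | C=C(Br)[C@@H](O[Si](C)(C)C(C)(C)C)[C@@H](O)C=C | intermediate
21 | 2-(bromomethyl)acrylic acid | C=C(CBr)C(=O)O | starting material
22 | (3S,4S)-2-bromo-3-[(tert-butyldimethylsilyl)oxy]hexa-1,5-dien-4-yl 2-(bromomethyl)prop-2-enoate | C=C(Br)[C@@H](O[Si](C)(C)C(C)(C)C)[C@@H](OC(=O)C(=C)CBr)C=C | intermediate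
23 | (5S)-3-(bromomethyl)-5-[(1S)-2-bromo-1-[(tert-butyldimethylsilyl)oxy]prop-2-en-1-yl]furan-2(5H)-one | C=C(Br)[C@@H](O[Si](C)(C)C(C)(C)C)[C@H]1OC(=O)C(CBr)=C1 | intermediate
24 | (4R,5S)-5-[(1S)-2-bromo-1-[(tert-butyldimethylsilyl)oxy]prop-2-en-1-yl]-4-{(1S)-1-hydroxy-2-[(2R)-2-methyl-3-oxo-2,3-dihydrofuran-2-yl]ethyl}-3-methylideneoxolan-2-one | C=C1C(=O)O[C@@H]([C@H]1[C@@H](O)C[C@@]2(C)OC=CC2=O)[C@H](O[Si](C)(C)C(C)(C)C)C(Br)=C | intermediate
25 | 3-methylbutanoic acid (isovaleric acid) | CC(C)CC(=O)O | starting material
26 | (1R)-1-[(2S,3R)-2-[(1S)-2-bromo-1-[(tert-butyldimethylsilyl)oxy]prop-2-en-1-yl]-4-methylidene-5-oxooxolan-3-yl]-2-[(2R)-2-methyl-3-oxo-2,3-dihydrofuran-2-yl]ethyl 3-methylbutanoate | C=C1C(=O)O[C@@H]([C@H]1[C@H](OC(=O)CC(C)C)C[C@@]2(C)OC=CC2=O)[C@H](O[Si](C)(C)C(C)(C)C)C(Br)=C | intermediate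
27 | dimethylamine adduct of 26 (4-[(dimethylamino)methyl]oxolanone, silyl ether retained, C11 epimers) | CN(C)CC1C(=O)O[C@@H]([C@H]1[C@H](OC(=O)CC(C)C)C[C@@]2(C)OC=CC2=O)[C@H](O[Si](C)(C)C(C)(C)C)C(Br)=C | intermediate
28 | (1R)-1-[(2S,3R)-2-[(1S)-2-bromo-1-hydroxyprop-2-en-1-yl]-4-[(dimethylamino)methyl]-5-oxooxolan-3-yl]-2-[(2R)-2-methyl-3-oxo-2,3-dihydrofuran-2-yl]ethyl 3-methylbutanoate (C11 epimers) | CN(C)CC1C(=O)O[C@@H]([C@H]1[C@H](OC(=O)CC(C)C)C[C@@]2(C)OC=CC2=O)[C@H](O)C(Br)=C | intermediate
29 | 13-(dimethylamino)-11,13-dihydro derivative of the target (macrocycle closed, C11 epimers) | CN(C)CC1C(=O)O[C@H]2[C@H]1[C@H](OC(=O)CC(C)C)C[C@@]1(C)OC(=CC1=O)C(=C)[C@H]2O | intermediate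
30 | N-methyl quaternary ammonium iodide of 29 | C[N+](C)(C)CC1C(=O)O[C@H]2[C@H]1[C@H](OC(=O)CC(C)C)C[C@@]1(C)OC(=CC1=O)C(=C)[C@H]2O.[I-] | intermediate
31 | CNP0409337.2 (5R,6S,7R,8R,10R) | C=C1C(=O)O[C@H]2[C@H]1[C@H](OC(=O)CC(C)C)C[C@@]1(C)OC(=CC1=O)C(=C)[C@H]2O | target

**Totals.** 17 steps in all. The longest linear sequence is 12 steps (steps 6–12, then 13–17); the other branch is steps 1–5.

**Steps most likely to fail**

Step 16. The alkenylpalladium may be reduced or couple intermolecularly faster than it closes the strained ten-membered ring, and the palladium enolate formed after closure may be protonated instead of undergoing the formal anti β-hydride elimination. The fallback separates bond formation from re-oxidation. It sets out from 28: a formate-terminated reductive Heck conjugate cyclisation (Pd(OAc)2, PPh3, HCO2Na, DMF, 80 °C, high dilution) should give the C2–C3-saturated macrocyclic dihydrofuranone F1. Ketone-selective silyl enol ether formation (LiN(SiMe3)2, Me3SiCl, −78 °C) and Saegusa–Ito dehydrogenation with Pd(OAc)2 then reinstall C2=C3, returning to the route at 29.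

Step 14. SN2 displacement at the congested C8 carbinol may be slow, with elimination across C7–C8 and conjugate addition of the phosphine to the methylene lactone competing. The fallback replaces inversion by oxidation–reduction. It sets out from 24: dimethylamine (then acetic acid) gives the amine-masked 8S alcohol F2, the mask preventing migration of the lactone alkene into conjugation once C8 is a ketone. Dess–Martin periodinane gives the amine-masked C8 ketone F3. Corey–Bakshi–Shibata reduction ((S)-methyl oxazaborolidine, BH3·SMe2, with the branched C7 side expected to act as the large group) gives the amine-masked 8R alcohol F4. Acylation with isovaleric anhydride and DMAP returns to the route at 27, which is desilylated as in step 15. Should step 13 deliver the 8R alcohol directly, the same plain acylation would replace step 14.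

Step 15. The amine may attack the unsubstituted furanone carbon C3 or the ester, and the mask may later be lost by retro-Michael elimination under the warm, basic conditions of step 16. The fallback uses a neutral mask with oxidative removal. It sets out from 26: benzeneselenol with catalytic Et3N, then HF·pyridine, gives the phenylselenomethyl seco bromide F5. The Heck closure under the conditions of step 16 gives the macrocyclic selenide F6. H2O2 at 0 °C triggers selenoxide syn-elimination, which can only form C11=C13, returning to the route at 31.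

**Further compounds**

F1 | step 16 | C2–C3-saturated macrocyclic dihydrofuranone (amine-masked, C3 and C11 undefined) | CN(C)CC1C(=O)O[C@H]2[C@H]1[C@H](OC(=O)CC(C)C)C[C@@]1(C)OC(CC1=O)C(=C)[C@H]2O
F2 | step 14 | amine-masked 8S alcohol (dimethylamine adduct of 24) | CN(C)CC1C(=O)O[C@@H]([C@H]1[C@@H](O)C[C@@]2(C)OC=CC2=O)[C@H](O[Si](C)(C)C(C)(C)C)C(Br)=C
F3 | step 14 | amine-masked C8 ketone | CN(C)CC1C(=O)O[C@@H]([C@H]1C(=O)C[C@@]2(C)OC=CC2=O)[C@H](O[Si](C)(C)C(C)(C)C)C(Br)=C
F4 | step 14 | amine-masked 8R alcohol | CN(C)CC1C(=O)O[C@@H]([C@H]1[C@H](O)C[C@@]2(C)OC=CC2=O)[C@H](O[Si](C)(C)C(C)(C)C)C(Br)=C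
F5 | step 15 | phenylselenomethyl seco bromide (C5 hydroxyl free) | c1ccccc1[Se]CC1C(=O)O[C@@H]([C@H]1[C@H](OC(=O)CC(C)C)C[C@@]2(C)OC=CC2=O)[C@H](O)C(Br)=C
F6 | step 15 | macrocyclic selenide | c1ccccc1[Se]CC1C(=O)O[C@H]2[C@H]1[C@H](OC(=O)CC(C)C)C[C@@]1(C)OC(=CC1=O)C(=C)[C@H]2O
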